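The route rests on never forcing an aryl group onto the ring D C2 oxygen, which is wedged between the C1 and C3 oxygens; ring E is grown on it instead. Ring E is a phenyl ether attached through C1, unsubstituted at C2 and C6 and oxygenated at C3, C4 and C5, so it can be cut into an aryloxyacetylene (E C1 and C2) and a 3,4-dialkoxycyclobutenone (E C3 to C6). One thermal benzannulation forms E C2–C3 and E C1–C6 and closes the ring at C3–C4. Its precursor is the terminal ethynyl ether of a ring D phenol (C1 benzyl ether, C3–C5 methyl ethers) with racemic 3-ethoxy-4-methoxycyclobutenone. An A–B–C triflate is then attached and every alkyl ether cleaved.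

Key step: step 7

Assumption: rings are lettered A (2,4,6-trihydroxyphenyl end) to E (3,4,5-trihydroxyphenyl end), with B C2–O–C C1, C C4–O–D C1 and D C2–O–E C1; 2,4,6-trimethoxyphenol, 2-bromo-4,6-dimethoxybenzaldehyde and 4-bromo-2,6-dimethoxybenzaldehyde are taken to be catalogue compounds; methyl and ethyl ethers are the permanent protection and the target has no stereocentre.

**Step 1**  
Reactants: 1 3,4,5-trimethoxyphenol  
Product: 2 5-(benzyloxy)-1,2,3-trimethoxybenzene  
Conditions: BnBr, K2CO3, acetone, reflux  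
Reagents that add atoms: benzyl bromide BrCc1ccccc1  
Why: Williamson etherification of the single phenol is routine, and the benzyl ether on the future D C1 oxygen withstands the Vilsmeier reagent, peracid, cold n-BuLi and the heat of step 7 before leaving by hydrogenolysis.

**Step 2**  
Reactants: 2 5-(benzyloxy)-1,2,3-trimethoxybenzene  
Product: 4 6-(benzyloxy)-2,3,4-trimethoxybenzaldehyde, via iminium salt 3 (not isolated)  
Conditions: POCl3, DMF, 0 → 70 °C; then H2O, 0 °C  
Reagents that add atoms: N,N-dimethylformamide CN(C)C=O; water O  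
Why: Vilsmeier–Haack formylation attacks the only kind of free ring position (the two are equivalent), ortho to the benzyloxy group and ortho/para to methoxy groups, so the carbon handle lands where the D C2 oxygen is required.

**Step 3**  
Reactants: 4 6-(benzyloxy)-2,3,4-trimethoxybenzaldehyde  
Product: 6 6-(benzyloxy)-2,3,4-trimethoxyphenol, via aryl formate 5 (not isolated)  
Conditions: mCPBA, CH2Cl2, 0 °C → rt; NaHCO3 wash; then K2CO3 (cat.), MeOH, rt  
Reagents that add atoms: mCPBA OOC(=O)c1cccc(Cl)c1  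
Why: Baeyer–Villiger (Dakin-type) oxidation works because the electron-rich 2,6-dialkoxyaryl group migrates to the peracid oxygen far faster than hydride, and the formate is methanolysed under mild base.

**Step 4**  
Reactants: 6 6-(benzyloxy)-2,3,4-trimethoxyphenol; 7 trichloroethylene  
Product: 9 1-(benzyloxy)-2-{[(E)-1,2-dichloroethenyl]oxy}-3,4,5-trimethoxybenzene, via dichloroacetylene 8 (not isolated)  
Conditions: K2CO3, DMF, 70 °C  
Reagents that add atoms: none  
Why: Base dehydrochlorinates trichloroethylene to dichloroacetylene, to which the phenoxide adds in anti fashion (the established dichlorovinylation of phenols), and so slim a two-carbon electrophile is not hindered by the flanking benzyloxy and methoxy groups.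

**Step 5**  
Reactants: 9 1-(benzyloxy)-2-{[(E)-1,2-dichloroethenyl]oxy}-3,4,5-trimethoxybenzene  
Product: 12 1-(benzyloxy)-2-(ethynyloxy)-3,4,5-trimethoxybenzene, via chloroalkynyl ether 10 (not isolated), via lithium acetylide 11 (not isolated)  
Conditions: n-BuLi (2.2 equiv), Et2O, −78 → −40 °C; then MeOH, −78 °C  
Reagents that add atoms: none  
Why: The standard dichlorovinyl ether to ynol ether conversion runs by elimination of HCl to the chloroalkyne, lithium–chlorine exchange and protonation; the terminal aryloxyacetylene is kept cold in solution and carried into step 7 without storage.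

**Step 6**  
Reactants: 13 methoxyacetyl chloride; 14 ethoxyacetylene  
Product: 16 rac-3-ethoxy-4-methoxycyclobut-2-en-1-one, via methoxyketene 15 (not isolated)  
Conditions: Et3N, Et2O/hexanes, 0 °C → rt, slow addition of 13 to excess 14  
Reagents that add atoms: none  
Why: Et3N dehydrochlorinates the acid chloride to methoxyketene, which undergoes the known regioselective ketene–alkoxyalkyne [2+2] cycloaddition (alkyne terminus to the ketene carbonyl carbon); the one stereocentre (C4) forms racemic and is erased in step 7.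

**Step 7**  
Reactants: 12 1-(benzyloxy)-2-(ethynyloxy)-3,4,5-trimethoxybenzene; 16 rac-3-ethoxy-4-methoxycyclobut-2-en-1-one  
Product: 21 5-[6-(benzyloxy)-2,3,4-trimethoxyphenoxy]-3-ethoxy-2-methoxyphenol, via vinylketene 17 (not isolated), via vinylcyclobutenone 18 (not isolated), via dienylketene 19 (not isolated), via cyclohexadienone 20 (not isolated)  
Conditions: 16 (1.5 equiv), toluene, 80 → 110 °C, sealed tube, argon; then K2CO3 (cat.), MeOH, rt  
Reagents that add atoms: none  
Why: Heating opens 16 by 4π-electrocyclic cleavage of its C1–C4 bond (the C4 methoxy group turns outward and lowers the barrier) to vinylketene 17, whose carbonyl carbon is attacked by the nucleophilic terminal carbon of ynol ether 12 in a [2+2] cycloaddition that gives 18 and forms E C2–C3 and E C1–C6; 18 reopens to dienylketene 19, which cyclises to dienone 20 and enolises to phenol 21. The closest known reaction type is the Danheiser benzannulation of cyclobutenones with alkoxyacetylenes, which delivers resorcinol monoethers. Ring E is closed by thermal disrotatory 6π-electrocyclisation of 19, which re-forms E C3–C4, and the sp3 carbon created there is aromatised at once. No stereocentre survives, since the centres of 16, 18 and 20 are racemic and transient. The selectivity needed is the orientation of the [2+2] step, and the polarisation of the O–C≡C–H unit (terminal carbon nucleophilic) secures it, placing the carbon that bears the ring D oxygen meta to the new hydroxyl and giving the 1-aryloxy-3,4,5-trioxygenated ring. The aryloxy group has no β-hydrogen, so the ynol ether cannot fragment to ketene and alkene on heating, and the final methanolysis returns any product acylated by excess vinylketene.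

**Step 8**  
Reactants: 21 5-[6-(benzyloxy)-2,3,4-trimethoxyphenoxy]-3-ethoxy-2-methoxyphenol  
Product: 22 1-(benzyloxy)-2-(3-ethoxy-4,5-dimethoxyphenoxy)-3,4,5-trimethoxybenzene  
Conditions: MeI, K2CO3, acetone, reflux  
Reagents that add atoms: iodomethane CI  
Why: Williamson methylation of the only free phenol (E C3–OH) is unhindered and blocks this oxygen so that ring D C1–OH can later be the sole nucleophile.

**Step 9**  
Reactants: 22 1-(benzyloxy)-2-(3-ethoxy-4,5-dimethoxyphenoxy)-3,4,5-trimethoxybenzene  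
Product: 23 2-(3-ethoxy-4,5-dimethoxyphenoxy)-3,4,5-trimethoxyphenol  
Conditions: H2 (1 atm), Pd/C, EtOAc/MeOH, rt  
Reagents that add atoms: none  
Why: Catalytic hydrogenolysis cleaves only the benzylic C–O bond, since methyl, ethyl and diaryl ethers are inert to H2 over Pd/C.

**Step 10**  
Reactants: 24 2,4,6-trimethoxyphenol; 25 2-bromo-4,6-dimethoxybenzaldehyde  
Product: 26 2,4-dimethoxy-6-(2,4,6-trimethoxyphenoxy)benzaldehyde  
Conditions: CuI (10 mol %), picolinic acid (20 mol %), K3PO4, DMSO, 90 °C, argon  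
Reagents that add atoms: none  
Why: Ullmann-type diaryl ether coupling under CuI/picolinic acid catalysis suits 2,6-disubstituted phenols, and the ortho-formyl group activates the aryl bromide, so the hindered oxygen is the nucleophile and the electrophile is the easy partner.

**Step 11**  
Reactants: 26 2,4-dimethoxy-6-(2,4,6-trimethoxyphenoxy)benzaldehyde  
Product: 28 2,4-dimethoxy-6-(2,4,6-trimethoxyphenoxy)phenol, via aryl formate 27 (not isolated)  
Conditions: mCPBA, CH2Cl2, 0 °C → rt; NaHCO3 wash; then K2CO3 (cat.), MeOH, rt  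
Reagents that add atoms: mCPBA OOC(=O)c1cccc(Cl)c1  
Why: Baeyer–Villiger oxidation with migration of the 2,6-dioxygenated aryl group turns the formyl carbon into the ring B C2 oxygen, and formate methanolysis unveils the next 2,6-disubstituted phenol.

**Step 12**  
Reactants: 28 2,4-dimethoxy-6-(2,4,6-trimethoxyphenoxy)phenol; 29 4-bromo-2,6-dimethoxybenzaldehyde  
Product: 30 4-[2,4-dimethoxy-6-(2,4,6-trimethoxyphenoxy)phenoxy]-2,6-dimethoxybenzaldehyde  
Conditions: CuI (10 mol %), picolinic acid (20 mol %), K3PO4, DMSO, 100 °C, argon  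
Reagents that add atoms: none  
Why: A second Ullmann-type coupling joins a hindered phenol to an aryl bromide that has no ortho substituent and is activated by the para-formyl group, the combination for which copper catalysis is reliable.

**Step 13**  
Reactants: 30 4-[2,4-dimethoxy-6-(2,4,6-trimethoxyphenoxy)phenoxy]-2,6-dimethoxybenzaldehyde  
Product: 32 4-[2,4-dimethoxy-6-(2,4,6-trimethoxyphenoxy)phenoxy]-2,6-dimethoxyphenol, via aryl formate 31 (not isolated)  
Conditions: mCPBA, CH2Cl2, 0 °C → rt; NaHCO3 wash; then K2CO3 (cat.), MeOH, rt  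
Reagents that add atoms: mCPBA OOC(=O)c1cccc(Cl)c1  
Why: Baeyer–Villiger oxidation of the 2,6-dimethoxybenzaldehyde (aryl migration) followed by formate methanolysis places the oxygen at ring C C4.

**Step 14**  
Reactants: 32 4-[2,4-dimethoxy-6-(2,4,6-trimethoxyphenoxy)phenoxy]-2,6-dimethoxyphenol  
Product: 33 4-[2,4-dimethoxy-6-(2,4,6-trimethoxyphenoxy)phenoxy]-2,6-dimethoxyphenyl trifluoromethanesulfonate  
Conditions: Tf2O, pyridine, CH2Cl2, 0 °C  
Reagents that add atoms: triflic anhydride O=S(=O)(OS(=O)(=O)C(F)(F)F)C(F)(F)F  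
Why: O-Sulfonylation of the phenol turns ring C C4 into an electrophile, and the two flanking methoxy groups shield the sulfur atom against later S–O cleavage.

**Step 15**  
Reactants: 33 4-[2,4-dimethoxy-6-(2,4,6-trimethoxyphenoxy)phenoxy]-2,6-dimethoxyphenyl trifluoromethanesulfonate; 23 2-(3-ethoxy-4,5-dimethoxyphenoxy)-3,4,5-trimethoxyphenol  
Product: 34 1-{4-[2,4-dimethoxy-6-(2,4,6-trimethoxyphenoxy)phenoxy]-2,6-dimethoxyphenoxy}-2-(3-ethoxy-4,5-dimethoxyphenoxy)-3,4,5-trimethoxybenzene  
Conditions: Pd(OAc)2 (5 mol %), tBuXPhos (10 mol %), K3PO4, toluene, 100 °C, argon  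
Reagents that add atoms: none  
Why: Palladium-catalysed C–O cross-coupling (Buchwald–Hartwig etherification) of an aryl triflate and a phenol should succeed because the bulky di-tert-butylbiarylphosphine and the doubly ortho-substituted aryl group on palladium both favour C–O reductive elimination, and ring D C1–OH is the only free phenol.

**Step 16**  
Reactants: 34 1-{4-[2,4-dimethoxy-6-(2,4,6-trimethoxyphenoxy)phenoxy]-2,6-dimethoxyphenoxy}-2-(3-ethoxy-4,5-dimethoxyphenoxy)-3,4,5-trimethoxybenzene  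
Product: 35 5-{4-[2,4-dihydroxy-6-(2,4,6-trihydroxyphenoxy)phenoxy]-2,6-dihydroxyphenoxy}-4-(3,4,5-trihydroxyphenoxy)benzene-1,2,3-triol (CNP0243665.0)  
Conditions: BBr3 (2 equiv per ether), CH2Cl2, −78 °C → rt, argon; then H2O, 0 °C  
Reagents that add atoms: none  
Why: BBr3 coordinates each alkyl aryl ether oxygen and bromide removes the methyl or ethyl group by SN2 attack at sp3 carbon, a path closed to the four diaryl ether bonds, so all thirteen hydroxyls should be released with the skeleton intact.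

**Compound list**

```
1 | 3,4,5-trimethoxyphenol | COc1cc(O)cc(OC)c1OC | starting material
2 | 5-(benzyloxy)-1,2,3-trimethoxybenzene | COc1cc(OCc2ccccc2)cc(OC)c1OC | intermediate
3 | [6-(benzyloxy)-2,3,4-trimethoxybenzylidene]dimethyliminium dichlorophosphate | C[N+](C)=Cc1c(OCc2ccccc2)cc(OC)c(OC)c1OC.[O-]P(=O)(Cl)Cl | intermediate (not isolated)
4 | 6-(benzyloxy)-2,3,4-trimethoxybenzaldehyde | O=Cc1c(OCc2ccccc2)cc(OC)c(OC)c1OC | intermediate
5 | 6-(benzyloxy)-2,3,4-trimethoxyphenyl formate | O=COc1c(OCc2ccccc2)cc(OC)c(OC)c1OC | intermediate (not isolated)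
6 | 6-(benzyloxy)-2,3,4-trimethoxyphenol | Oc1c(OCc2ccccc2)cc(OC)c(OC)c1OC | intermediate
7 | trichloroethylene | ClC=C(Cl)Cl | starting material
8 | dichloroacetylene | ClC#CCl | intermediate (not isolated)
9 | 1-(benzyloxy)-2-{[(E)-1,2-dichloroethenyl]oxy}-3,4,5-trimethoxybenzene | COc1cc(OCc2ccccc2)c(O/C(Cl)=C\Cl)c(OC)c1OC | intermediate
10 | 1-(benzyloxy)-2-[(chloroethynyl)oxy]-3,4,5-trimethoxybenzene | COc1cc(OCc2ccccc2)c(OC#CCl)c(OC)c1OC | intermediate (not isolated)
11 | lithium [6-(benzyloxy)-2,3,4-trimethoxyphenoxy]ethynide | COc1cc(OCc2ccccc2)c(OC#C[Li])c(OC)c1OC | intermediate (not isolated)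
12 | 1-(benzyloxy)-2-(ethynyloxy)-3,4,5-trimethoxybenzene (ring D ynol ether) | COc1cc(OCc2ccccc2)c(OC#C)c(OC)c1OC | intermediate
13 | methoxyacetyl chloride | COCC(=O)Cl | starting material
14 | ethoxyacetylene | CCOC#C | starting material
15 | methoxyketene | COC=C=O | intermediate (not isolated)
16 | rac-3-ethoxy-4-methoxycyclobut-2-en-1-one (racemic) | O=C1C=C(OCC)C1OC | intermediate
17 | (3Z)-3-ethoxy-4-methoxybuta-1,3-dien-1-one | O=C=C/C(OCC)=C/OC | intermediate (not isolated)
18 | rac-3-[6-(benzyloxy)-2,3,4-trimethoxyphenoxy]-4-[(Z)-1-ethoxy-2-methoxyethenyl]cyclobut-2-en-1-one (racemic) | O=C1C=C(Oc2c(OCc3ccccc3)cc(OC)c(OC)c2OC)C1/C(OCC)=C/OC | intermediate (not isolated)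
19 | (3E,5Z)-3-[6-(benzyloxy)-2,3,4-trimethoxyphenoxy]-5-ethoxy-6-methoxyhexa-1,3,5-trien-1-one | O=C=C/C(Oc1c(OCc2ccccc2)cc(OC)c(OC)c1OC)=C\C(OCC)=C\OC | intermediate (not isolated)
20 | rac-3-[6-(benzyloxy)-2,3,4-trimethoxyphenoxy]-5-ethoxy-6-methoxycyclohexa-2,4-dien-1-one (racemic) | O=C1C=C(Oc2c(OCc3ccccc3)cc(OC)c(OC)c2OC)C=C(OCC)C1OC | intermediate (not isolated)
21 | 5-[6-(benzyloxy)-2,3,4-trimethoxyphenoxy]-3-ethoxy-2-methoxyphenol (D–E ether, E C3–OH free) | COc1cc(OCc2ccccc2)c(Oc2cc(O)c(OC)c(OCC)c2)c(OC)c1OC | intermediate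
22 | 1-(benzyloxy)-2-(3-ethoxy-4,5-dimethoxyphenoxy)-3,4,5-trimethoxybenzene | COc1cc(OCc2ccccc2)c(Oc2cc(OC)c(OC)c(OCC)c2)c(OC)c1OC | intermediate
23 | 2-(3-ethoxy-4,5-dimethoxyphenoxy)-3,4,5-trimethoxyphenol (D–E ether, D C1–OH free) | COc1cc(O)c(Oc2cc(OC)c(OC)c(OCC)c2)c(OC)c1OC | intermediate
24 | 2,4,6-trimethoxyphenol | COc1cc(OC)c(O)c(OC)c1 | starting material
25 | 2-bromo-4,6-dimethoxybenzaldehyde | COc1cc(Br)c(C=O)c(OC)c1 | starting material
26 | 2,4-dimethoxy-6-(2,4,6-trimethoxyphenoxy)benzaldehyde | COc1cc(Oc2c(OC)cc(OC)cc2OC)c(C=O)c(OC)c1 | intermediate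
27 | 2,4-dimethoxy-6-(2,4,6-trimethoxyphenoxy)phenyl formate | COc1cc(Oc2c(OC)cc(OC)cc2OC)c(OC=O)c(OC)c1 | intermediate (not isolated)
28 | 2,4-dimethoxy-6-(2,4,6-trimethoxyphenoxy)phenol (A–B phenol) | COc1cc(Oc2c(OC)cc(OC)cc2OC)c(O)c(OC)c1 | intermediate
29 | 4-bromo-2,6-dimethoxybenzaldehyde | COc1cc(Br)cc(OC)c1C=O | starting material
30 | 4-[2,4-dimethoxy-6-(2,4,6-trimethoxyphenoxy)phenoxy]-2,6-dimethoxybenzaldehyde | COc1cc(Oc2c(OC)cc(OC)cc2Oc2c(OC)cc(OC)cc2OC)cc(OC)c1C=O | intermediate
31 | 4-[2,4-dimethoxy-6-(2,4,6-trimethoxyphenoxy)phenoxy]-2,6-dimethoxyphenyl formate | COc1cc(Oc2c(OC)cc(OC)cc2Oc2c(OC)cc(OC)cc2OC)cc(OC)c1OC=O | intermediate (not isolated)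
32 | 4-[2,4-dimethoxy-6-(2,4,6-trimethoxyphenoxy)phenoxy]-2,6-dimethoxyphenol (A–B–C phenol) | COc1cc(Oc2c(OC)cc(OC)cc2Oc2c(OC)cc(OC)cc2OC)cc(OC)c1O | intermediate
33 | 4-[2,4-dimethoxy-6-(2,4,6-trimethoxyphenoxy)phenoxy]-2,6-dimethoxyphenyl trifluoromethanesulfonate (A–B–C triflate) | COc1cc(Oc2c(OC)cc(OC)cc2Oc2c(OC)cc(OC)cc2OC)cc(OC)c1OS(=O)(=O)C(F)(F)F | intermediate
34 | 1-{4-[2,4-dimethoxy-6-(2,4,6-trimethoxyphenoxy)phenoxy]-2,6-dimethoxyphenoxy}-2-(3-ethoxy-4,5-dimethoxyphenoxy)-3,4,5-trimethoxybenzene (protected pentamer) | COc1cc(Oc2c(OC)cc(OC)cc2Oc2c(OC)cc(OC)cc2OC)cc(OC)c1Oc1cc(OC)c(OC)c(OC)c1Oc1cc(OC)c(OC)c(OCC)c1 | intermediate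
35 | 5-{4-[2,4-dihydroxy-6-(2,4,6-trihydroxyphenoxy)phenoxy]-2,6-dihydroxyphenoxy}-4-(3,4,5-trihydroxyphenoxy)benzene-1,2,3-triol (CNP0243665.0) | Oc1cc(O)c(Oc2cc(O)cc(O)c2Oc2cc(O)c(Oc3cc(O)c(O)c(O)c3Oc3cc(O)c(O)c(O)c3)c(O)c2)c(O)c1 | target
```

**Step count and risk**

Total step count: 16. Longest linear sequence: 10 steps (1 to 35 through steps 1–5, 7–9, 15 and 16).

Step 7. The terminal aryloxyacetylene may oligomerise, and the vinylketene may dimerise or acylate the phenol product, faster than the [2+2] addition and 6π closure run to completion. The fallback abandons the benzannulation for a copper-catalysed ether coupling in which the crowded oxygen is the nucleophile. It sets out from phenol 6, which is coupled with commercial 5-bromo-1,2,3-trimethoxybenzene (CuI, picolinic acid, K3PO4, DMSO, 90 °C) to 1-(benzyloxy)-3,4,5-trimethoxy-2-(3,4,5-trimethoxyphenoxy)benzene F1. Hydrogenolysis (H2, Pd/C) gives 3,4,5-trimethoxy-2-(3,4,5-trimethoxyphenoxy)phenol F2. Coupling with triflate 33 under the step 15 conditions gives the tridecamethyl ether of the target F3, and BBr3 as in step 16 comes back to the route at 35.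

Step 15. Oxidative addition and C–O reductive elimination at the electron-rich, doubly flanked ring C carbon may be too slow, so that S–O cleavage of the triflate by phenoxide or reduction of the triflate prevails. The fallback reverses the polarity and uses a copper-mediated oxidative coupling in which the hindered ring C phenol is the nucleophile. It sets out from 23, which Tf2O and pyridine convert into 2-(3-ethoxy-4,5-dimethoxyphenoxy)-3,4,5-trimethoxyphenyl trifluoromethanesulfonate F4. Miyaura borylation (B2pin2, Pd(dppf)Cl2, KOAc, dioxane, 90 °C) gives 2-[2-(3-ethoxy-4,5-dimethoxyphenoxy)-3,4,5-trimethoxyphenyl]-4,4,5,5-tetramethyl-1,3,2-dioxaborolane F5. NaIO4 and NH4OAc in aqueous acetone free [2-(3-ethoxy-4,5-dimethoxyphenoxy)-3,4,5-trimethoxyphenyl]boronic acid F6. Chan–Lam–Evans coupling of F6 with phenol 32 (Cu(OAc)2, pyridine, 4 Å molecular sieves, air, CH2Cl2, rt) comes back to the route at 34.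

Step 16. Dealkylation may stop short of all thirteen ethers (the ethyl ether and the flanked methyl ethers being slowest), and the pyrogallol-type rings D and E may oxidise in air while the very polar product is isolated. The fallback is a capture-and-release end-game. It sets out from 34: after BBr3 treatment the crude polyphenol is not isolated but acetylated (Ac2O, pyridine, argon) to the tridecaacetate of the target F7, which is stable and can be separated on silica from partly alkylated material. Acid methanolysis under degassed conditions (HCl cat., MeOH, rt) comes back to the route at 35.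

**Further compounds**

```
F1 | step 7 | 1-(benzyloxy)-3,4,5-trimethoxy-2-(3,4,5-trimethoxyphenoxy)benzene | COc1cc(OCc2ccccc2)c(Oc2cc(OC)c(OC)c(OC)c2)c(OC)c1OC
F2 | step 7 | 3,4,5-trimethoxy-2-(3,4,5-trimethoxyphenoxy)phenol | COc1cc(O)c(Oc2cc(OC)c(OC)c(OC)c2)c(OC)c1OC
F3 | step 7 | 1-{4-[2,4-dimethoxy-6-(2,4,6-trimethoxyphenoxy)phenoxy]-2,6-dimethoxyphenoxy}-3,4,5-trimethoxy-2-(3,4,5-trimethoxyphenoxy)benzene | COc1cc(Oc2c(OC)cc(OC)cc2Oc2c(OC)cc(OC)cc2OC)cc(OC)c1Oc1cc(OC)c(OC)c(OC)c1Oc1cc(OC)c(OC)c(OC)c1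
F4 | step 15 | 2-(3-ethoxy-4,5-dimethoxyphenoxy)-3,4,5-trimethoxyphenyl trifluoromethanesulfonate | COc1cc(OS(=O)(=O)C(F)(F)F)c(Oc2cc(OC)c(OC)c(OCC)c2)c(OC)c1OC
F5 | step 15 | 2-[2-(3-ethoxy-4,5-dimethoxyphenoxy)-3,4,5-trimethoxyphenyl]-4,4,5,5-tetramethyl-1,3,2-dioxaborolane | COc1cc(B2OC(C)(C)C(C)(C)O2)c(Oc2cc(OC)c(OC)c(OCC)c2)c(OC)c1OC
F6 | step 15 | [2-(3-ethoxy-4,5-dimethoxyphenoxy)-3,4,5-trimethoxyphenyl]boronic acid | COc1cc(B(O)O)c(Oc2cc(OC)c(OC)c(OCC)c2)c(OC)c1OC
F7 | step 16 | tridecaacetate of 35 | CC(=O)Oc1cc(OC(C)=O)c(Oc2cc(OC(C)=O)cc(OC(C)=O)c2Oc2cc(OC(C)=O)c(Oc3cc(OC(C)=O)c(OC(C)=O)c(OC(C)=O)c3Oc3cc(OC(C)=O)c(OC(C)=O)c(OC(C)=O)c3)c(OC(C)=O)c2)c(OC(C)=O)c1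
```
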